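Start from a small charge: 0.0550 M of reagent, held in Saturday's and Sunday's runs and again in noon and autumn, while the substrate moves.

in all of them: free catalyst 6.5 mM

| charge | substrate | reagent | remark | time |
|---|---|---|---|---|
| Saturday's | 0.071 M | 0.055 M | run made earlier |  |
| Sunday's | 0.11 M | 0.055 M | run made earlier |  |
| noon | 0.050 M | 0.0550 M |  | 8.0 h |
| autumn | 0.080 M | 0.0550 M |  | 12 h |

1. the flask that ends with the higher amount of target, in percent of the substrate charged, or "neither" when 2 percentage points or less lies between them (noon / autumn / neither)
2. final target, as a percentage of the substrate charged, in noon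
3. final target, as a percentage of the substrate charged, in autumn

- what may be going on: substrate + free catalyst -> catalyst intermediate A; catalyst intermediate A -> catalyst intermediate B; reagent + catalyst intermediate B <-> catalyst intermediate C; catalyst intermediate C -> by-product + catalyst intermediate D; catalyst intermediate D -> free catalyst + target

| Saturday's: time / h | Saturday's: target / % | Sunday's: time / h | Sunday's: target / % |
|---|---|---|---|
| 1.33 | 16.9 | 0.417 | 3.0 |
| 3.00 | 34.9 | 1.00 | 8.8 |
| 4.00 | 43.9 | 2.50 | 21.2 |
| 6.00 | 55.8 | 6.00 | 37.4 |

(each reading ± 0.3 percentage points)

Read the last readings of the two runs against each other in molar terms. At 6.00 h Saturday's run holds 0.0396 M of target and Sunday's 0.0411 M, though the substrate charges were 0.071 M and 0.11 M. So watch the reagent: the proposed cycle spends one reagent per target.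

Autumn's ratio is 68.8 %. Call this ratio, reagent charge over substrate charge, the reagent ceiling: in this cycle, while it stands under 100 percent, reagent is the limiting reagent and target, in percent of the substrate charged, stops at the ceiling.

Now read the time column. Saturday's reagent not yet turned into target is 54.9 % at 3.00 h; squared, that gives 30.1 %, and the 6.00 h row reads 28.0 %. Equal spans take roughly equal factors, so treat reagent as pseudo-first-order. Sunday's last row leaves 25.2 %; take 26.6 % per 6.00 h.

My reckoning for autumn: 12 h is twice that span, so the ceiling times the part turned gives 63.9 %. Noon's ratio is 110 %, so substrate limits it instead. The same pace gives 91.2 % for noon, but take that as high: Saturday's, with the leaner substrate, left more reagent unturned.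

The forecast says noon, with 85 % for noon and 64.5 % for autumn, on this ground: “autumn is capped by stoichiometry”. Its noon figure stands below mine, and its autumn figure above mine.

Noon ends at 84.3 % and autumn at 65.0 %, so noon gives more.

    substrate + free catalyst → catalyst intermediate A (k = 160 M⁻¹ h⁻¹)
    catalyst intermediate A → catalyst intermediate B (k = 800 h⁻¹)
    reagent + catalyst intermediate B ⇌ catalyst intermediate C (K = 7.70 M⁻¹, k = 100 M⁻¹ h⁻¹)
    catalyst intermediate C → by-product + catalyst intermediate D (k = 11.0 h⁻¹)
    catalyst intermediate D → free catalyst + target (k = 200 h⁻¹)

Left standing, autumn reaches 68.8 % at 120 h, with reagent at 0 %, and that is its ceiling of 68.8 %. Apply the ceiling to a neighbour flask, noon's recipe with 0.022 M of reagent: the ratio is 44.0 %, and at 8.00 h that neighbour holds 38.4 % of target with 12 % of its reagent still unbound.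

The data were computed with made-up constants; scatter was added.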